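**Retrosynthetic overview**
1. Target 31 ← tetra-MOM diol 28 (carbamoylation, acid deprotection) ← macrocyclic bis-(Z)-alkene 26. Both benzylic C–O bonds and the centres C1, C2, C14 and C15 come from one reagent-controlled syn hydroboration–oxidation (key step).
2. 26 (the only ring made, 22-membered, closed last) ← two B-alkyl Suzuki–Miyaura couplings of (Z)-2-iodopropenyl arenes, at C2–C3 (fragment union) and at C15–C16 (ring closure).
3. The two halves 16 and 19 ← one racemic aryl vinyl carbinol carbonate 7 plus butylzinc bromide or (4,4-dichlorobutyl)zinc bromide, by a new enantioconvergent iridium allyl–alkyl coupling with enantiomeric ligands (sets C7 and C20), then vinyl-to-butenyl homologation.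
4. 7 ← 3,5-dihydroxybenzaldehyde (MOM ethers, acetal, ortho-lithiation, acrolein, Boc2O); the dichlorobutyl unit ← CH2Cl2 and 1,3-dibromopropane.

Assumption: the SMILES is read literally as (1R,2S,7S,14R,15S,20S) (bridge numbering: C1/C14 carbamate carbons, C2/C15 methyl carbons, C7 butyl carbon, C20 dichlorobutyl carbon; ring A carries C1 and C20, ring B carries C14 and C7), so C7 and C20 have opposite spatial sense about the pseudo-twofold axis and the two halves are made with enantiomeric ligands.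

**Route**

Step 1
Reactants: 1 3,5-dihydroxybenzaldehyde
Product: 2 3,5-bis(methoxymethoxy)benzaldehyde
Conditions: NaH (2.4 equiv), MOMCl (2.5 equiv), THF/DMF, 0 °C to rt
Reagents that add atoms: chloromethyl methyl ether (MOMCl), COCCl
Why: Williamson O-alkylation of both phenoxides gives MOM ethers, which later direct the ortho-lithiation and are removed by mild acid at the end.

Step 2
Reactants: 2 3,5-bis(methoxymethoxy)benzaldehyde
Product: 3 1-(dimethoxymethyl)-3,5-bis(methoxymethoxy)benzene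
Conditions: HC(OMe)3, MeOH, PPTS (5 mol %), rt
Reagents that add atoms: trimethyl orthoformate, COC(OC)OC
Why: acid-catalysed acetalisation masks the aldehyde against n-BuLi and 9-BBN, and aryl MOM ethers are stable to PPTS at rt.

Step 3
Reactants: 3 1-(dimethoxymethyl)-3,5-bis(methoxymethoxy)benzene; 4 acrolein
Product: 7 tert-butyl 1-[4-(dimethoxymethyl)-2,6-bis(methoxymethoxy)phenyl]prop-2-en-1-yl carbonate (racemic), via aryllithium 5 (not isolated), via lithium alkoxide 6 (not isolated)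
Conditions: n-BuLi (1.1 equiv), THF, 0 °C, 1 h; 4, −78 °C; Boc2O, −78 to 0 °C; chromatography on Et3N-deactivated silica
Reagents that add atoms: di-tert-butyl dicarbonate, CC(C)(C)OC(=O)OC(=O)OC(C)(C)C
Why: directed ortho-metalation at the position between the two cooperating OMOM groups, 1,2-addition to acrolein and O-acylation in one pot give the branched allylic carbonate, deliberately racemic because the next step is enantioconvergent.

Step 4
Reactants: 8 1,3-dibromopropane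
Product: 9 4-bromo-1,1-dichlorobutane
Conditions: CH2Cl2 (1 equiv), LiN(i-Pr)2, THF, −100 °C; then 8 (3 equiv), DMPU, −100 to −60 °C; distillation
Reagents that add atoms: dichloromethane, ClCCl
Why: SN2 alkylation of the carbenoid dichloromethyllithium by a primary bromide, with excess dibromide to stop at monoalkylation.

Step 5
Reactants: 7 tert-butyl 1-[4-(dimethoxymethyl)-2,6-bis(methoxymethoxy)phenyl]prop-2-en-1-yl carbonate (racemic); 10 butylzinc bromide
Product: 11 5-(dimethoxymethyl)-2-[(3S)-hept-1-en-3-yl]-1,3-bis(methoxymethoxy)benzene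
Conditions: [Ir(cod)Cl]2 (4 mol %), (S)-L (16 mol %), 10 (0.5 M in THF, 2 equiv), toluene/THF, rt; L = BINOL-derived N-(5H-dibenzo[b,f]azepin-5-yl)phosphoramidite
Reagents that add atoms: none
Why: Proposed new method: iridium-catalysed enantioconvergent allyl–alkyl coupling of a racemic 1-(2,6-dialkoxyaryl)allyl carbonate with an alkylzinc bromide; the monovalent iridium–(phosphoramidite, olefin) complex ionises either carbonate enantiomer (helped by the electron-rich ring) to trivalent η3-allyliridium species that equilibrate by π–σ–π isomerisation, and C–C bond formation at the branched benzylic terminus on the ligand-controlled face sets the (S)-centre; the closest known reaction is the Ir/(phosphoramidite, olefin)-catalysed coupling of racemic aryl vinyl carbinol carbonates with alkylzinc bromides, not yet shown for di-ortho-substituted aryl groups, and the ligand-to-product sense must be confirmed (the ligand enantiomers are exchanged if it is opposite).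

Step 6
Reactants: 9 4-bromo-1,1-dichlorobutane; 7 tert-butyl 1-[4-(dimethoxymethyl)-2,6-bis(methoxymethoxy)phenyl]prop-2-en-1-yl carbonate (racemic)
Product: 13 2-[(3R)-7,7-dichlorohept-1-en-3-yl]-5-(dimethoxymethyl)-1,3-bis(methoxymethoxy)benzene, via (4,4-dichlorobutyl)zinc bromide 12 (not isolated)
Conditions: 9, Zn dust, LiCl, THF, 40 °C; then 7, [Ir(cod)Cl]2 (4 mol %), (R)-L (16 mol %), toluene/THF, rt
Reagents that add atoms: none
Why: Proposed new method: the same iridium-catalysed enantioconvergent allyl–alkyl coupling as in step 5 (ionisation to equilibrating trivalent η3-allyliridium species, branched-selective C–C bond formation), run with the enantiomeric ligand to give the opposite spatial sense at the new centre and with a zinc reagent whose unactivated CHCl2 group is inert to zinc insertion and to the catalyst; the closest known reaction is again the Ir/(phosphoramidite, olefin) coupling of aryl vinyl carbinol carbonates with functionalised alkylzinc bromides.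

Step 7
Reactants: 11 5-(dimethoxymethyl)-2-[(3S)-hept-1-en-3-yl]-1,3-bis(methoxymethoxy)benzene; 14 vinyl bromide
Product: 16 5-(dimethoxymethyl)-1,3-bis(methoxymethoxy)-2-[(5S)-non-1-en-5-yl]benzene, via alkylborane 15 (not isolated)
Conditions: 9-BBN (1.3 equiv), THF, rt to 40 °C; then 3 M aq K3PO4, 14 (1 M in THF, 4 equiv), Pd(dppf)Cl2 (5 mol %), THF/DMF, rt
Reagents that add atoms: none
Why: anti-Markovnikov hydroboration of the vinyl group followed by B-alkyl Suzuki–Miyaura coupling lengthens the arm by two carbons to the butenyl linker without touching the stereocentre.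

Step 8
Reactants: 13 2-[(3R)-7,7-dichlorohept-1-en-3-yl]-5-(dimethoxymethyl)-1,3-bis(methoxymethoxy)benzene; 14 vinyl bromide
Product: 19 4-[(5R)-9,9-dichloronon-1-en-5-yl]-3,5-bis(methoxymethoxy)benzaldehyde, via alkylborane 17 (not isolated), via dimethyl acetal 18 (not isolated)
Conditions: 9-BBN (1.3 equiv), THF, rt to 40 °C; then 3 M aq K3PO4, 14 (4 equiv), Pd(dppf)Cl2 (5 mol %), THF/DMF, rt; then 1 M HCl, THF, 0 °C, 20 min
Reagents that add atoms: water, O
Why: the same hydroboration/B-alkyl Suzuki–Miyaura homologation, followed by acetal hydrolysis in the acidic work-up, which is much faster than aryl MOM cleavage.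

Step 9
Reactants: 19 4-[(5R)-9,9-dichloronon-1-en-5-yl]-3,5-bis(methoxymethoxy)benzaldehyde
Product: 20 2-[(5R)-9,9-dichloronon-1-en-5-yl]-5-[(1Z)-2-iodoprop-1-en-1-yl]-1,3-bis(methoxymethoxy)benzene
Conditions: EtPPh3I, n-BuLi, THF, rt; I2 (1.0 equiv), −78 °C; NaN(SiMe3)2, −20 °C; 19, −78 to −20 °C
Reagents that add atoms: ethyltriphenylphosphonium iodide, CC[P+](c1ccccc1)(c1ccccc1)c1ccccc1.[I-]; iodine, II
Why: Wittig olefination with the α-iodo ylide (Stork–Zhao type) gives the (Z)-iodoalkene with iodine cis to the arene, which fixes the geometry of the later trisubstituted alkene.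

Step 10
Reactants: 16 5-(dimethoxymethyl)-1,3-bis(methoxymethoxy)-2-[(5S)-non-1-en-5-yl]benzene; 20 2-[(5R)-9,9-dichloronon-1-en-5-yl]-5-[(1Z)-2-iodoprop-1-en-1-yl]-1,3-bis(methoxymethoxy)benzene
Product: 23 4-{(5S,10Z)-11-[4-((5R)-9,9-dichloronon-1-en-5-yl)-3,5-bis(methoxymethoxy)phenyl]-10-methylundec-10-en-5-yl}-3,5-bis(methoxymethoxy)benzaldehyde, via alkylborane 21 (not isolated), via dimethyl acetal 22 (not isolated)
Conditions: 16 (1.15 equiv), 9-BBN (1.2 equiv), THF, rt; 3 M aq Cs2CO3; then 20 (1.0 equiv), Pd(dppf)Cl2 (5 mol %), AsPh3 (10 mol %), DMF, rt; then 1 M HCl, THF, 0 °C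
Reagents that add atoms: water, O
Why: B-alkyl Suzuki–Miyaura coupling with retention at the alkenyl iodide forms the C2–C3 bond and the (Z)-trisubstituted alkene; residual B–H is destroyed by the aqueous base before 20 is added, so its terminal alkene stays free.

Step 11
Reactants: 23 4-{(5S,10Z)-11-[4-((5R)-9,9-dichloronon-1-en-5-yl)-3,5-bis(methoxymethoxy)phenyl]-10-methylundec-10-en-5-yl}-3,5-bis(methoxymethoxy)benzaldehyde
Product: 24 2-{(5S,10Z)-11-[4-((5R)-9,9-dichloronon-1-en-5-yl)-3,5-bis(methoxymethoxy)phenyl]-10-methylundec-10-en-5-yl}-5-[(1Z)-2-iodoprop-1-en-1-yl]-1,3-bis(methoxymethoxy)benzene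
Conditions: EtPPh3I, n-BuLi, THF, rt; I2 (1.0 equiv), −78 °C; NaN(SiMe3)2, −20 °C; 23, −78 to −20 °C
Reagents that add atoms: ethyltriphenylphosphonium iodide, CC[P+](c1ccccc1)(c1ccccc1)c1ccccc1.[I-]; iodine, II
Why: the same α-iodo Wittig olefination installs the second (Z)-iodoalkene; the alkenes and the CHCl2 group are inert to the ylide at low temperature.

Step 12
Reactants: 24 2-{(5S,10Z)-11-[4-((5R)-9,9-dichloronon-1-en-5-yl)-3,5-bis(methoxymethoxy)phenyl]-10-methylundec-10-en-5-yl}-5-[(1Z)-2-iodoprop-1-en-1-yl]-1,3-bis(methoxymethoxy)benzene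
Product: 26 (1Z,7S,14Z,20S)-7-butyl-20-(4,4-dichlorobutyl)-2,15-dimethyl-tetrakis(methoxymethoxy)[7.7]paracyclophane-1,14-diene, via alkylborane 25 (not isolated)
Conditions: 9-BBN (1.5 equiv), THF, rt; then syringe-pump addition (12 h) to Pd(dppf)Cl2 (20 mol %), AsPh3 (40 mol %), Cs2CO3, DMF/THF/H2O, 50 °C, final 1 mM
Reagents that add atoms: none
Why: ring-closing B-alkyl Suzuki–Miyaura coupling forms the C15–C16 bond and the 22-membered ring; 9-BBN selects the terminal alkene over the trisubstituted styrene and the alkenyl iodide, and the two in-ring cis alkenes pre-fold the chain.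

Step 13
Reactants: 26 (1Z,7S,14Z,20S)-7-butyl-20-(4,4-dichlorobutyl)-2,15-dimethyl-tetrakis(methoxymethoxy)[7.7]paracyclophane-1,14-diene
Product: 28 (1R,2S,7S,14R,15S,20S)-7-butyl-20-(4,4-dichlorobutyl)-2,15-dimethyl-tetrakis(methoxymethoxy)[7.7]paracyclophane-1,14-diol, via bis(isopinocampheylborane) adduct 27 (not isolated)
Conditions: (−)-IpcBH2 (from (+)-α-pinene, preformed in THF, 3 equiv), THF, −25 to 0 °C, 24 h; then 3 M NaOH, 30% H2O2, 0 °C to rt
Reagents that add atoms: hydrogen peroxide, OO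
Why: Brown asymmetric hydroboration–oxidation puts boron on each benzylic carbon by syn addition to the (Z)-alkene and oxidises C–B to C–O with retention, so both key C–O bonds and C1, C2, C14 and C15 are set in one operation with the face chosen by the reagent (this IpcBH2 enantiomer is predicted by analogy with 1-methylcycloalkenes and is checked on a model styrene first; the antipode is used if the sense is opposite).

Step 14
Reactants: 28 (1R,2S,7S,14R,15S,20S)-7-butyl-20-(4,4-dichlorobutyl)-2,15-dimethyl-tetrakis(methoxymethoxy)[7.7]paracyclophane-1,14-diol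
Product: 30 (1R,2S,7S,14R,15S,20S)-7-butyl-20-(4,4-dichlorobutyl)-2,15-dimethyl-tetrakis(methoxymethoxy)[7.7]paracyclophane-1,14-diyl dicarbamate, via bis(N-trichloroacetylcarbamate) 29 (not isolated)
Conditions: Cl3CC(O)NCO (2.5 equiv), CH2Cl2, 0 °C; then K2CO3, MeOH, rt
Reagents that add atoms: trichloroacetyl isocyanate, O=C=NC(=O)C(Cl)(Cl)Cl
Why: addition of the secondary alcohols to the acyl isocyanate and methanolysis of the trichloroacetyl group give the primary carbamates with the C–O stereocentres untouched.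

Step 15
Reactants: 30 (1R,2S,7S,14R,15S,20S)-7-butyl-20-(4,4-dichlorobutyl)-2,15-dimethyl-tetrakis(methoxymethoxy)[7.7]paracyclophane-1,14-diyl dicarbamate
Product: 31 target: (1R,2S,7S,14R,15S,20S)-7-butyl-20-(4,4-dichlorobutyl)-2,15-dimethyl-tetrahydroxy[7.7]paracyclophane-1,14-diyl dicarbamate
Conditions: 3 M aq HCl, i-PrOH/THF, 35 °C
Reagents that add atoms: none
Why: acid hydrolysis of the four aryl MOM acetals; the benzylic carbamates should survive because the ring oxygens are meta to the benzylic carbons and do not stabilise a benzylic cation.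

**Compound list**
1 | 3,5-dihydroxybenzaldehyde | O=Cc1cc(O)cc(O)c1 | starting material
2 | 3,5-bis(methoxymethoxy)benzaldehyde | O=Cc1cc(OCOC)cc(OCOC)c1 | intermediate
3 | 1-(dimethoxymethyl)-3,5-bis(methoxymethoxy)benzene | COC(OC)c1cc(OCOC)cc(OCOC)c1 | intermediate
4 | acrolein (prop-2-enal) | C=CC=O | starting material
5 | [4-(dimethoxymethyl)-2,6-bis(methoxymethoxy)phenyl]lithium | [Li]c1c(OCOC)cc(cc1OCOC)C(OC)OC | intermediate
6 | lithium 1-[4-(dimethoxymethyl)-2,6-bis(methoxymethoxy)phenyl]prop-2-en-1-olate (racemic) | [Li+].[O-]C(C=C)c1c(OCOC)cc(cc1OCOC)C(OC)OC | intermediate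
7 | tert-butyl 1-[4-(dimethoxymethyl)-2,6-bis(methoxymethoxy)phenyl]prop-2-en-1-yl carbonate (racemic) | C=CC(OC(=O)OC(C)(C)C)c1c(OCOC)cc(cc1OCOC)C(OC)OC | intermediate
8 | 1,3-dibromopropane | BrCCCBr | starting material
9 | 4-bromo-1,1-dichlorobutane | ClC(Cl)CCCBr | intermediate
10 | butylzinc bromide | CCCC[Zn]Br | starting material
11 | 5-(dimethoxymethyl)-2-[(3S)-hept-1-en-3-yl]-1,3-bis(methoxymethoxy)benzene | CCCC[C@H](c1c(OCOC)cc(cc1OCOC)C(OC)OC)C=C | intermediate
12 | (4,4-dichlorobutyl)zinc bromide | ClC(Cl)CCC[Zn]Br | intermediate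
13 | 2-[(3R)-7,7-dichlorohept-1-en-3-yl]-5-(dimethoxymethyl)-1,3-bis(methoxymethoxy)benzene | ClC(Cl)CCC[C@@H](c1c(OCOC)cc(cc1OCOC)C(OC)OC)C=C | intermediate
14 | vinyl bromide (bromoethene) | C=CBr | starting material
15 | 9-{(3R)-3-[4-(dimethoxymethyl)-2,6-bis(methoxymethoxy)phenyl]heptyl}-9-borabicyclo[3.3.1]nonane (same spatial arrangement as 11) | CCCC[C@H](c1c(OCOC)cc(cc1OCOC)C(OC)OC)CCB2C3CCCC2CCC3 | intermediate
16 | 5-(dimethoxymethyl)-1,3-bis(methoxymethoxy)-2-[(5S)-non-1-en-5-yl]benzene | CCCC[C@H](c1c(OCOC)cc(cc1OCOC)C(OC)OC)CCC=C | intermediate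
17 | 9-{(3S)-7,7-dichloro-3-[4-(dimethoxymethyl)-2,6-bis(methoxymethoxy)phenyl]heptyl}-9-borabicyclo[3.3.1]nonane (same spatial arrangement as 13) | ClC(Cl)CCC[C@@H](c1c(OCOC)cc(cc1OCOC)C(OC)OC)CCB2C3CCCC2CCC3 | intermediate
18 | 2-[(5R)-9,9-dichloronon-1-en-5-yl]-5-(dimethoxymethyl)-1,3-bis(methoxymethoxy)benzene | ClC(Cl)CCC[C@@H](c1c(OCOC)cc(cc1OCOC)C(OC)OC)CCC=C | intermediate
19 | 4-[(5R)-9,9-dichloronon-1-en-5-yl]-3,5-bis(methoxymethoxy)benzaldehyde | ClC(Cl)CCC[C@@H](c1c(OCOC)cc(C=O)cc1OCOC)CCC=C | intermediate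
20 | 2-[(5R)-9,9-dichloronon-1-en-5-yl]-5-[(1Z)-2-iodoprop-1-en-1-yl]-1,3-bis(methoxymethoxy)benzene | ClC(Cl)CCC[C@@H](c1c(OCOC)cc(/C=C(I)/C)cc1OCOC)CCC=C | intermediate
21 | 9-{(5S)-5-[4-(dimethoxymethyl)-2,6-bis(methoxymethoxy)phenyl]nonyl}-9-borabicyclo[3.3.1]nonane | CCCC[C@H](c1c(OCOC)cc(cc1OCOC)C(OC)OC)CCCCB2C3CCCC2CCC3 | intermediate
22 | 2-{(5S,10Z)-11-[4-((5R)-9,9-dichloronon-1-en-5-yl)-3,5-bis(methoxymethoxy)phenyl]-10-methylundec-10-en-5-yl}-5-(dimethoxymethyl)-1,3-bis(methoxymethoxy)benzene | COC(OC)c1cc(OCOC)c([C@@H](CCCC)CCCC/C(C)=C\c2cc(OCOC)c([C@H](CCCC(Cl)Cl)CCC=C)c(OCOC)c2)c(OCOC)c1 | intermediate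
23 | 4-{(5S,10Z)-11-[4-((5R)-9,9-dichloronon-1-en-5-yl)-3,5-bis(methoxymethoxy)phenyl]-10-methylundec-10-en-5-yl}-3,5-bis(methoxymethoxy)benzaldehyde | O=Cc1cc(OCOC)c([C@@H](CCCC)CCCC/C(C)=C\c2cc(OCOC)c([C@H](CCCC(Cl)Cl)CCC=C)c(OCOC)c2)c(OCOC)c1 | intermediate
24 | 2-{(5S,10Z)-11-[4-((5R)-9,9-dichloronon-1-en-5-yl)-3,5-bis(methoxymethoxy)phenyl]-10-methylundec-10-en-5-yl}-5-[(1Z)-2-iodoprop-1-en-1-yl]-1,3-bis(methoxymethoxy)benzene | C/C(I)=C/c1cc(OCOC)c([C@@H](CCCC)CCCC/C(C)=C\c2cc(OCOC)c([C@H](CCCC(Cl)Cl)CCC=C)c(OCOC)c2)c(OCOC)c1 | intermediate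
25 | B-alkyl-9-borabicyclo[3.3.1]nonane adduct of 24 (boron on the terminal carbon of the nonenyl chain, all stereo-elements as in 24) | C/C(I)=C/c1cc(OCOC)c([C@@H](CCCC)CCCC/C(C)=C\c2cc(OCOC)c([C@H](CCCC(Cl)Cl)CCCCB3C4CCCC3CCC4)c(OCOC)c2)c(OCOC)c1 | intermediate
26 | (1Z,7S,14Z,20S)-7-butyl-20-(4,4-dichlorobutyl)-2,15-dimethyl-tetrakis(methoxymethoxy)[7.7]paracyclophane-1,14-diene (OMOM groups on the four ring carbons flanking C7 and C20) | CCCC[C@H]1CCCC/C(C)=C\c2cc(OCOC)c(c(OCOC)c2)[C@H](CCCC(Cl)Cl)CCCC/C(C)=C\c2cc(OCOC)c1c(OCOC)c2 | intermediate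
27 | 1,14-bis[(isopinocampheyl)boranyl] adduct of 26 (boron on C1 and C14, hydrogen on C2 and C15, syn; isopinocampheyl from (+)-α-pinene) | CCCC[C@H]1CCCC[C@H](C)[C@@H]([BH][C@@H]3C[C@@H]4C[C@H]([C@H]3C)C4(C)C)c2cc(OCOC)c(c(OCOC)c2)[C@H](CCCC(Cl)Cl)CCCC[C@H](C)[C@@H]([BH][C@@H]3C[C@@H]4C[C@H]([C@H]3C)C4(C)C)c2cc(OCOC)c1c(OCOC)c2 | intermediate
28 | (1R,2S,7S,14R,15S,20S)-7-butyl-20-(4,4-dichlorobutyl)-2,15-dimethyl-tetrakis(methoxymethoxy)[7.7]paracyclophane-1,14-diol | CCCC[C@H]1CCCC[C@H](C)[C@@H](O)c2cc(OCOC)c(c(OCOC)c2)[C@H](CCCC(Cl)Cl)CCCC[C@H](C)[C@@H](O)c2cc(OCOC)c1c(OCOC)c2 | intermediate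
29 | 1,14-bis(N-trichloroacetylcarbamate) of 28 | CCCC[C@H]1CCCC[C@H](C)[C@@H](OC(=O)NC(=O)C(Cl)(Cl)Cl)c2cc(OCOC)c(c(OCOC)c2)[C@H](CCCC(Cl)Cl)CCCC[C@H](C)[C@@H](OC(=O)NC(=O)C(Cl)(Cl)Cl)c2cc(OCOC)c1c(OCOC)c2 | intermediate
30 | (1R,2S,7S,14R,15S,20S)-7-butyl-20-(4,4-dichlorobutyl)-2,15-dimethyl-tetrakis(methoxymethoxy)[7.7]paracyclophane-1,14-diyl dicarbamate | CCCC[C@H]1CCCC[C@H](C)[C@@H](OC(N)=O)c2cc(OCOC)c(c(OCOC)c2)[C@H](CCCC(Cl)Cl)CCCC[C@H](C)[C@@H](OC(N)=O)c2cc(OCOC)c1c(OCOC)c2 | intermediate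
31 | (1R,2S,7S,14R,15S,20S)-7-butyl-20-(4,4-dichlorobutyl)-2,15-dimethyl-tetrahydroxy[7.7]paracyclophane-1,14-diyl dicarbamate (CNP0135078.1) | CCCC[C@H]1CCCC[C@H](C)[C@@H](OC(N)=O)c2cc(O)c(c(O)c2)[C@H](CCCC(Cl)Cl)CCCC[C@H](C)[C@@H](OC(N)=O)c2cc(O)c1c(O)c2 | target

**Step count and risks**

Total steps: 15. Longest linear sequence: 12 (steps 1, 2, 3, 6, 8, 9, 10, 11, 12, 13, 14, 15).

The three steps most likely to fail:

Step 5 (new iridium allyl–alkyl coupling). The di-ortho-substituted aryl group may twist out of conjugation with the allyl unit, giving linear product, low ee or no reaction. The fallback is known auxiliary chemistry that sets out from 3 and comes back at 16. Compound 3 is lithiated as in step 3 and quenched with DMF to give 4-(dimethoxymethyl)-2,6-bis(methoxymethoxy)benzaldehyde F1. Horner–Wadsworth–Emmons olefination (LiCl, i-Pr2NEt, MeCN) with the known reagent diethyl {2-[(4S)-4-benzyl-2-oxo-1,3-oxazolidin-3-yl]-2-oxoethyl}phosphonate gives the (E)-enoyl imide (4S)-4-benzyl-3-{(2E)-3-[4-(dimethoxymethyl)-2,6-bis(methoxymethoxy)phenyl]prop-2-enoyl}-1,3-oxazolidin-2-one F2. Conjugate addition of n-BuMgBr/CuBr·SMe2 (THF, −40 °C) to the magnesium-chelated s-cis imide, on the face away from the benzyl group, gives (4S)-4-benzyl-3-{(3S)-3-[4-(dimethoxymethyl)-2,6-bis(methoxymethoxy)phenyl]heptanoyl}-1,3-oxazolidin-2-one F3. LiBH4 (THF, MeOH) removes the auxiliary to give (3S)-3-[4-(dimethoxymethyl)-2,6-bis(methoxymethoxy)phenyl]heptan-1-ol F4. I2, PPh3 and imidazole give 5-(dimethoxymethyl)-2-[(3S)-1-iodoheptan-3-yl]-1,3-bis(methoxymethoxy)benzene F5. CH2=CHMgBr with CuI (10 mol %) in THF then gives 16, so step 7 is not needed.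

Step 6 (the same new coupling with the functionalised zinc reagent). It carries the substrate risk of step 5 plus the added risk of the dichloroalkylzinc reagent. The fallback is the same known auxiliary chemistry; it sets out from 3 and 9 and comes back at 18, which is hydrolysed to 19 as in step 8. The aldehyde F1 (made as above) is olefinated with the (4R)-phosphonate to (4R)-4-benzyl-3-{(2E)-3-[4-(dimethoxymethyl)-2,6-bis(methoxymethoxy)phenyl]prop-2-enoyl}-1,3-oxazolidin-2-one F6. Compound 9 and Mg (THF, 0 °C) give (4,4-dichlorobutyl)magnesium bromide F7, which with CuBr·SMe2 adds to F6 to give (4R)-4-benzyl-3-{(3R)-7,7-dichloro-3-[4-(dimethoxymethyl)-2,6-bis(methoxymethoxy)phenyl]heptanoyl}-1,3-oxazolidin-2-one F8. LiBH4 gives (3R)-7,7-dichloro-3-[4-(dimethoxymethyl)-2,6-bis(methoxymethoxy)phenyl]heptan-1-ol F9. I2, PPh3 and imidazole give 2-[(3R)-7,7-dichloro-1-iodoheptan-3-yl]-5-(dimethoxymethyl)-1,3-bis(methoxymethoxy)benzene F10. CH2=CHMgBr with CuI gives 18.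

Step 12 (macrocyclisation). The aqueous-base borane coupling may give oligomers or protodeboronation at high dilution. The fallback sets out from 24 and comes back at 26, and replaces the in situ borane by a discrete organozinc and a base-free Negishi ring closure. Compound 24 is hydroborated to 25 as in step 12 and treated with I2 and NaOMe (MeOH, 0 °C) to give the primary iodide, 24 with its terminal CH=CH2 turned into CH2CH2I, F11. Zinc insertion (Zn dust, LiCl, THF, 35 °C; the alkenyl iodide does not insert at this temperature) gives the alkylzinc iodide F12. Slow addition of F12 to Pd(PPh3)4 (10 mol %) in THF/N-methylpyrrolidinone at 50 °C closes the same C15–C16 bond with retention of the alkene geometry to give 26.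

**Further compounds**
F1 | step 5 | 4-(dimethoxymethyl)-2,6-bis(methoxymethoxy)benzaldehyde | O=Cc1c(OCOC)cc(cc1OCOC)C(OC)OC
F2 | step 5 | (4S)-4-benzyl-3-{(2E)-3-[4-(dimethoxymethyl)-2,6-bis(methoxymethoxy)phenyl]prop-2-enoyl}-1,3-oxazolidin-2-one | O=C1OC[C@H](Cc2ccccc2)N1C(=O)/C=C/c3c(OCOC)cc(cc3OCOC)C(OC)OC
F3 | step 5 | (4S)-4-benzyl-3-{(3S)-3-[4-(dimethoxymethyl)-2,6-bis(methoxymethoxy)phenyl]heptanoyl}-1,3-oxazolidin-2-one | O=C1OC[C@H](Cc2ccccc2)N1C(=O)C[C@H](CCCC)c3c(OCOC)cc(cc3OCOC)C(OC)OC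
F4 | step 5 | (3S)-3-[4-(dimethoxymethyl)-2,6-bis(methoxymethoxy)phenyl]heptan-1-ol | OCC[C@H](CCCC)c1c(OCOC)cc(cc1OCOC)C(OC)OC
F5 | step 5 | 5-(dimethoxymethyl)-2-[(3S)-1-iodoheptan-3-yl]-1,3-bis(methoxymethoxy)benzene | ICC[C@H](CCCC)c1c(OCOC)cc(cc1OCOC)C(OC)OC
F6 | step 6 | (4R)-4-benzyl-3-{(2E)-3-[4-(dimethoxymethyl)-2,6-bis(methoxymethoxy)phenyl]prop-2-enoyl}-1,3-oxazolidin-2-one | O=C1OC[C@@H](Cc2ccccc2)N1C(=O)/C=C/c3c(OCOC)cc(cc3OCOC)C(OC)OC
F7 | step 6 | (4,4-dichlorobutyl)magnesium bromide | ClC(Cl)CCC[Mg]Br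
F8 | step 6 | (4R)-4-benzyl-3-{(3R)-7,7-dichloro-3-[4-(dimethoxymethyl)-2,6-bis(methoxymethoxy)phenyl]heptanoyl}-1,3-oxazolidin-2-one | O=C1OC[C@@H](Cc2ccccc2)N1C(=O)C[C@@H](CCCC(Cl)Cl)c3c(OCOC)cc(cc3OCOC)C(OC)OC
F9 | step 6 | (3R)-7,7-dichloro-3-[4-(dimethoxymethyl)-2,6-bis(methoxymethoxy)phenyl]heptan-1-ol | OCC[C@@H](CCCC(Cl)Cl)c1c(OCOC)cc(cc1OCOC)C(OC)OC
F10 | step 6 | 2-[(3R)-7,7-dichloro-1-iodoheptan-3-yl]-5-(dimethoxymethyl)-1,3-bis(methoxymethoxy)benzene | ICC[C@@H](CCCC(Cl)Cl)c1c(OCOC)cc(cc1OCOC)C(OC)OC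
F11 | step 12 | primary iodide: 24 with the terminal CH=CH2 of the nonenyl chain converted to CH2CH2I (all stereo-elements as in 24) | C/C(I)=C/c1cc(OCOC)c([C@@H](CCCC)CCCC/C(C)=C\c2cc(OCOC)c([C@H](CCCC(Cl)Cl)CCCCI)c(OCOC)c2)c(OCOC)c1
F12 | step 12 | alkylzinc iodide from F11 (zinc on the former CH2I carbon, alkenyl iodide intact) | C/C(I)=C/c1cc(OCOC)c([C@@H](CCCC)CCCC/C(C)=C\c2cc(OCOC)c([C@H](CCCC(Cl)Cl)CCCC[Zn]I)c(OCOC)c2)c(OCOC)c1
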